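Retrosynthetic overview
1. Last ring: the 19-membered lactam, closed at N–C1 by macrolactamisation of a seco amino acid; C3–C4 comes from a B-alkyl Suzuki–Miyaura coupling with methyl (Z)-3-iodoacrylate, C6/C7 from a (Z)-γ-methoxyallylboration of a C7 enal, C8=C9 from a Still–Gennari olefination of a C9 aldehyde.
2. Aryl–C15 by Negishi coupling of a C15 alkylzinc with a silylated 3-bromo-5-nitrophenol; C15 is the former carbonyl carbon of a temporary γ-lactone that is opened by hydride.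
3. Key disconnection C13–C14: ring-closing metathesis of the methacrylate ester of the C12 carbinol closes the butenolide ring O12–C15(=O)–C14=C13–C12; hydrogenation in the same flask, anti to the C12 side chain, sets C14.
4. Enabling feature: C12 carries an oxygen and C15 lies 1,4 to it across C13–C14, so C15 at the acid oxidation level can be tied to O12 as an ester; C13 and C14 then are the two alkene termini of a 1,6-diene that closes to a five-membered ring with the new stereocentre next to C12.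
5. C10–C12 from methyl (S)-3-hydroxy-2-methylpropanoate by iridium-catalysed anti-(benzoyloxy)allylation; the arene is bought, so the ring order is butenolide/γ-lactone (step 8, opened in step 9), then the macrolactam (step 24).

Key step: step 8

Atom labels: C1–C15 is the ansa-chain numbering from the amide carbonyl (C1) to the benzylic CH2 (C15); O11 and O12 are the oxygens on C11 and C12. TBS = tert-butyldimethylsilyl, TIPS = triisopropylsilyl, TBSO/TIPSO = the silyloxy groups, Ipc = isopinocampheyl.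
Assumption: (S)-SEGPHOS is taken as the ligand antipode that gives the 11R,12S adduct in step 4; if the sense of induction is the opposite, the mirror-image ligand is used.

Step 1
Reactants: 1 methyl (S)-3-hydroxy-2-methylpropanoate
Product: 2 methyl (S)-3-(TBSO)-2-methylpropanoate
Conditions: TBSCl, imidazole, DMF, 0 °C to rt
Reagents that add atoms: tert-butyldimethylsilyl chloride, C[Si](C)(Cl)C(C)(C)C
Why: Imidazole-promoted silylation of the primary alcohol (silyl ether formation) leaves the C10 stereocentre untouched.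

Step 2
Reactants: 2 methyl (S)-3-(TBSO)-2-methylpropanoate
Product: 3 (R)-3-(TBSO)-2-methylpropan-1-ol
Conditions: i-Bu2AlH (2.2 equiv), CH2Cl2, −78 to 0 °C; aqueous work-up
Reagents that add atoms: none
Why: Hydride reduction of the ester to the primary alcohol spares the silyl ether and the configuration (only the descriptor changes).

Step 3
Reactants: 4 acrolein; 5 benzoic anhydride
Product: 6 prop-2-ene-1,1-diyl dibenzoate
Conditions: FeCl3 (2 mol %), CH2Cl2, 0 °C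
Reagents that add atoms: none
Why: Lewis-acid-catalysed acylal formation, in which the anhydride adds across the aldehyde C=O of acrolein, gives the geminal dibenzoate used as allyl donor.

Step 4
Reactants: 3 (R)-3-(TBSO)-2-methylpropan-1-ol; 6 prop-2-ene-1,1-diyl dibenzoate
Product: 7 (3S,4R,5S)-6-(TBSO)-4-hydroxy-5-methylhex-1-en-3-yl benzoate
Conditions: [Ir(cod)Cl]2 (2.5 mol %), (S)-SEGPHOS (5 mol %), 4-cyano-3-nitrobenzoic acid (10 mol %), K3PO4 (20 mol %), THF, 60 °C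
Reagents that add atoms: none
Why: Iridium-catalysed transfer-hydrogenative carbonyl (acyloxy)allylation (Krische-type, redox-neutral from the alcohol): 3 is dehydrogenated in situ, the aldehyde is trapped through a closed chair transition state by the (E)-σ-(benzoyloxy)allyl iridium species, which gives the 11,12-anti relation, and the ligand sets C11 (R) and C12 (S) by catalyst control, while C10 is not epimerised because the aldehyde never accumulates.

Step 5
Reactants: 7 (3S,4R,5S)-6-(TBSO)-4-hydroxy-5-methylhex-1-en-3-yl benzoate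
Product: 8 (3S,4R,5S)-4,6-bis(TBSO)-5-methylhex-1-en-3-yl benzoate
Conditions: TBSOTf, 2,6-lutidine, CH2Cl2, −78 to 0 °C
Reagents that add atoms: tert-butyldimethylsilyl trifluoromethanesulfonate, CC(C)(C)[Si](C)(C)OS(=O)(=O)C(F)(F)F
Why: Silylation of the hindered secondary alcohol with the silyl triflate and a non-nucleophilic base should not let the neighbouring benzoate migrate.

Step 6
Reactants: 8 (3S,4R,5S)-4,6-bis(TBSO)-5-methylhex-1-en-3-yl benzoate
Product: 9 (3S,4R,5S)-4,6-bis(TBSO)-5-methylhex-1-en-3-ol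
Conditions: i-Bu2AlH (2.5 equiv), CH2Cl2, −78 °C
Reagents that add atoms: none
Why: Reductive cleavage of the benzoate at −78 °C frees O12 without the alkoxide conditions that would allow 1,2-silyl migration from O11.

Step 7
Reactants: 9 (3S,4R,5S)-4,6-bis(TBSO)-5-methylhex-1-en-3-ol; 10 methacryloyl chloride
Product: 11 (3S,4R,5S)-4,6-bis(TBSO)-5-methylhex-1-en-3-yl 2-methylprop-2-enoate
Conditions: Et3N, DMAP (cat.), CH2Cl2, 0 °C
Reagents that add atoms: none
Why: DMAP-catalysed acylation of the allylic alcohol with the acid chloride installs the ester tether that carries C15, C14 and the C14 methyl group.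

Step 8
Reactants: 11 (3S,4R,5S)-4,6-bis(TBSO)-5-methylhex-1-en-3-yl 2-methylprop-2-enoate
Product: 13 (3S,5S)-5-[(1R,2S)-1,3-bis(TBSO)-2-methylpropyl]-3-methyloxolan-2-one, via butenolide 12 (not isolated)
Conditions: second-generation Grubbs catalyst (5 mol %), toluene, high dilution, 80 °C, argon sparge; then solvent exchange to EtOAc, Rh/Al2O3, H2 (1 atm), rt
Reagents that add atoms: none
Why: Ring-closing alkene metathesis, then hydrogenation in the same flask: the ruthenium alkylidene loads on the monosubstituted C13 vinyl group, adds to the 1,1-disubstituted methacrylate alkene by [2+2] cycloaddition and cycloreverts with loss of ethene, which forms the C13=C14 bond. The closest known reaction type is the metathesis of allylic methacrylates to 3-methylfuran-2(5H)-ones with second-generation ruthenium carbenes. The ring closed is the five-membered butenolide O12–C15(=O)–C14=C13–C12, an endocyclic alkene-forming closure of a 1,6-diene that runs through the s-cis ester rotamer, which is populated at 80 °C. The new stereocentre C14 is controlled by C12: H2 is delivered on the rhodium surface to the butenolide face opposite the branched bis(silyloxy) side chain, so the C14 methyl ends cis to that chain (3S,5S), which is the C12/C14 relation of the target. The step needs chemoselectivity and face selectivity; the substrate holds only the two alkenes that must react, and the size of the C12 substituent secures the facial bias. Rh/Al2O3 is used instead of palladium so that the allylic C12–O bond is not cleaved.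

Step 9
Reactants: 13 (3S,5S)-5-[(1R,2S)-1,3-bis(TBSO)-2-methylpropyl]-3-methyloxolan-2-one
Product: 14 (2S,4S,5R,6S)-5,7-bis(TBSO)-2,6-dimethylheptane-1,4-diol
Conditions: LiBH4, THF, 0 °C to rt
Reagents that add atoms: none
Why: Hydride reduction of the lactone to the 1,4-diol opens the temporary ring under non-enolising conditions, so C14 should keep its configuration.

Step 10
Reactants: 14 (2S,4S,5R,6S)-5,7-bis(TBSO)-2,6-dimethylheptane-1,4-diol
Product: 15 (2S,3R,4S,6S)-1,3-bis(TBSO)-7-iodo-2,6-dimethylheptan-4-ol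
Conditions: I2, PPh3, imidazole, CH2Cl2, 0 °C
Reagents that add atoms: iodine, I-I
Why: Appel-type iodination is selective for the primary C15 hydroxyl over the hindered secondary C12 hydroxyl, and iodide displacement of the primary alkoxyphosphonium ion should outrun ring closure by O12 at 0 °C.

Step 11
Reactants: 15 (2S,3R,4S,6S)-1,3-bis(TBSO)-7-iodo-2,6-dimethylheptan-4-ol
Product: 16 (2S,3R,4S,6S)-1,3-bis(TBSO)-7-iodo-4-methoxy-2,6-dimethylheptane
Conditions: Me3OBF4, 1,8-bis(dimethylamino)naphthalene, CH2Cl2, 0 °C to rt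
Reagents that add atoms: trimethyloxonium tetrafluoroborate, C[O+](C)C.F[B-](F)(F)F
Why: O-Methylation with the trimethyloxonium salt and a hindered amine base (Meerwein methylation) needs no alkoxide, so neither silyl migration nor displacement of the iodide by O12 is expected.

Step 12
Reactants: 17 3-bromo-5-nitrophenol
Product: 18 (3-bromo-5-nitrophenoxy)triisopropylsilane
Conditions: TIPSCl, imidazole, DMF, rt
Reagents that add atoms: chlorotriisopropylsilane, CC(C)[Si](Cl)(C(C)C)C(C)C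
Why: Silylation of the phenol gives a protecting group that tolerates the later organometallic and mildly basic steps and falls to fluoride at the end.

Step 13
Reactants: 16 (2S,3R,4S,6S)-1,3-bis(TBSO)-7-iodo-4-methoxy-2,6-dimethylheptane; 18 (3-bromo-5-nitrophenoxy)triisopropylsilane
Product: 20 (2S,3R,4S,6R)-1,3-bis(TBSO)-4-methoxy-2,6-dimethyl-7-[3-nitro-5-(TIPSO)phenyl]heptane, via alkylzinc iodide 19 (not isolated)
Conditions: Zn dust (activated with TMSCl and 1,2-dibromoethane), DMF, rt to 35 °C; then 18, Pd2(dba)3 (2.5 mol %), SPhos (10 mol %), rt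
Reagents that add atoms: none
Why: Negishi C(sp3)–C(sp2) cross-coupling, in which zinc inserts into the primary C–I bond and the alkylzinc iodide couples with the aryl bromide at zerovalent palladium, tolerates the nitro group and does not touch the C14 stereocentre.

Step 14
Reactants: 20 (2S,3R,4S,6R)-1,3-bis(TBSO)-4-methoxy-2,6-dimethyl-7-[3-nitro-5-(TIPSO)phenyl]heptane
Product: 21 (2S,3R,4S,6R)-3-(TBSO)-4-methoxy-2,6-dimethyl-7-[3-nitro-5-(TIPSO)phenyl]heptan-1-ol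
Conditions: camphorsulfonic acid (10 mol %), MeOH/CH2Cl2 (1:1), 0 °C
Reagents that add atoms: none
Why: Acid-catalysed methanolysis removes the primary silyl ether selectively and leaves the hindered secondary TBS ether and the aryl TIPS ether in place.

Step 15
Reactants: 21 (2S,3R,4S,6R)-3-(TBSO)-4-methoxy-2,6-dimethyl-7-[3-nitro-5-(TIPSO)phenyl]heptan-1-ol
Product: 22 (2R,3R,4S,6R)-3-(TBSO)-4-methoxy-2,6-dimethyl-7-[3-nitro-5-(TIPSO)phenyl]heptanal
Conditions: TEMPO (10 mol %), PhI(OAc)2, CH2Cl2, rt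
Reagents that add atoms: none
Why: Oxoammonium (TEMPO) oxidation with PhI(OAc)2 as terminal oxidant gives the aldehyde under conditions mild enough to avoid epimerisation at C10.

Step 16
Reactants: 22 (2R,3R,4S,6R)-3-(TBSO)-4-methoxy-2,6-dimethyl-7-[3-nitro-5-(TIPSO)phenyl]heptanal; 23 ethyl 2-[bis(2,2,2-trifluoroethoxy)phosphoryl]propanoate
Product: 24 ethyl (2Z,4S,5R,6S,8R)-5-(TBSO)-6-methoxy-2,4,8-trimethyl-9-[3-nitro-5-(TIPSO)phenyl]non-2-enoate
Conditions: KN(SiMe3)2, 18-crown-6, THF, −78 °C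
Reagents that add atoms: none
Why: Still–Gennari olefination, in which the bis(trifluoroethyl)phosphonate anion adds under kinetic control and eliminates fast, gives the (Z)-trisubstituted enoate with C7 cis to C10.

Step 17
Reactants: 24 ethyl (2Z,4S,5R,6S,8R)-5-(TBSO)-6-methoxy-2,4,8-trimethyl-9-[3-nitro-5-(TIPSO)phenyl]non-2-enoate
Product: 25 (2Z,4S,5R,6S,8R)-5-(TBSO)-6-methoxy-2,4,8-trimethyl-9-[3-nitro-5-(TIPSO)phenyl]non-2-en-1-ol
Conditions: i-Bu2AlH (2.5 equiv), CH2Cl2, −78 °C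
Reagents that add atoms: none
Why: 1,2-Reduction of the enoate to the allylic alcohol at −78 °C keeps the Z geometry and should spare the nitro group.

Step 18
Reactants: 25 (2Z,4S,5R,6S,8R)-5-(TBSO)-6-methoxy-2,4,8-trimethyl-9-[3-nitro-5-(TIPSO)phenyl]non-2-en-1-ol
Product: 26 (2Z,4S,5R,6S,8R)-5-(TBSO)-6-methoxy-2,4,8-trimethyl-9-[3-nitro-5-(TIPSO)phenyl]non-2-enal
Conditions: TEMPO (10 mol %), PhI(OAc)2, CH2Cl2, 0 °C; used at once
Reagents that add atoms: none
Why: TEMPO oxidation of the allylic alcohol gives the (Z)-enal without acid or base strong enough to isomerise it to the E isomer.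

Step 19
Reactants: 26 (2Z,4S,5R,6S,8R)-5-(TBSO)-6-methoxy-2,4,8-trimethyl-9-[3-nitro-5-(TIPSO)phenyl]non-2-enal; 27 allyl methyl ether
Product: 29 (3S,4S,5Z,7S,8R,9S,11R)-8-(TBSO)-3,9-dimethoxy-5,7,11-trimethyl-12-[3-nitro-5-(TIPSO)phenyl]dodeca-1,5-dien-4-ol, via methoxyallylborane 28 (not isolated)
Conditions: 27, s-BuLi, THF, −78 °C; (+)-Ipc2BOMe; BF3·OEt2; then 26, −78 °C; NaBO3·4H2O, THF/H2O, rt
Reagents that add atoms: none
Why: Brown-type asymmetric γ-alkoxyallylboration, in which the (Z)-γ-methoxyallylborane adds through a closed chair transition state to give the 6,7-syn relation and the Ipc groups of (+)-Ipc2BOMe direct attack to the re face of the aldehyde, should give 6S,7S by reagent control.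

Step 20
Reactants: 29 (3S,4S,5Z,7S,8R,9S,11R)-8-(TBSO)-3,9-dimethoxy-5,7,11-trimethyl-12-[3-nitro-5-(TIPSO)phenyl]dodeca-1,5-dien-4-ol
Product: 31 (3S,4S,5Z,7S,8R,9S,11R)-8-(TBSO)-3,9-dimethoxy-5,7,11-trimethyl-12-[3-nitro-5-(TIPSO)phenyl]dodeca-1,5-dien-4-yl carbamate, via trichloroacetyl carbamate 30 (not isolated)
Conditions: Cl3CC(O)NCO, CH2Cl2, 0 °C; then neutral Al2O3, rt
Reagents that add atoms: trichloroacetyl isocyanate, O=C=NC(=O)C(Cl)(Cl)Cl
Why: Carbamoylation, in which the alcohol adds to the isocyanate and the trichloroacetyl group is then cleaved on alumina, leaves the primary carbamate with retention at C7.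

Step 21
Reactants: 31 (3S,4S,5Z,7S,8R,9S,11R)-8-(TBSO)-3,9-dimethoxy-5,7,11-trimethyl-12-[3-nitro-5-(TIPSO)phenyl]dodeca-1,5-dien-4-yl carbamate; 32 methyl (Z)-3-iodoprop-2-enoate
Product: 34 methyl (2Z,6S,7S,8Z,10S,11R,12S,14R)-7-(carbamoyloxy)-11-(TBSO)-6,12-dimethoxy-8,10,14-trimethyl-15-[3-nitro-5-(TIPSO)phenyl]pentadeca-2,8-dienoate, via alkylborane 33 (not isolated)
Conditions: 9-BBN (2.5 equiv), THF, 0 °C to rt; then 32, Pd(dppf)Cl2 (10 mol %), AsPh3, aq. K3PO4, DMF, rt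
Reagents that add atoms: none
Why: Anti-Markovnikov hydroboration of the terminal alkene with 9-BBN (the trisubstituted alkene is too hindered) followed by B-alkyl Suzuki–Miyaura coupling should proceed with retention of the Z geometry of the iodoacrylate.

Step 22
Reactants: 34 methyl (2Z,6S,7S,8Z,10S,11R,12S,14R)-7-(carbamoyloxy)-11-(TBSO)-6,12-dimethoxy-8,10,14-trimethyl-15-[3-nitro-5-(TIPSO)phenyl]pentadeca-2,8-dienoate
Product: 35 (2Z,6S,7S,8Z,10S,11R,12S,14R)-7-(carbamoyloxy)-11-(TBSO)-6,12-dimethoxy-8,10,14-trimethyl-15-[3-nitro-5-(TIPSO)phenyl]pentadeca-2,8-dienoic acid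
Conditions: Me3SnOH, 1,2-dichloroethane, 70 °C; dilute aq. HCl work-up
Reagents that add atoms: trimethyltin hydroxide, C[Sn](C)(C)O
Why: Ester hydrolysis with Me3SnOH under near-neutral conditions cleaves the methyl ester without attacking the carbamate, the aryl silyl ether or the Z alkene.

Step 23
Reactants: 35 (2Z,6S,7S,8Z,10S,11R,12S,14R)-7-(carbamoyloxy)-11-(TBSO)-6,12-dimethoxy-8,10,14-trimethyl-15-[3-nitro-5-(TIPSO)phenyl]pentadeca-2,8-dienoic acid
Product: 36 (2Z,6S,7S,8Z,10S,11R,12S,14R)-15-[3-amino-5-(TIPSO)phenyl]-7-(carbamoyloxy)-11-(TBSO)-6,12-dimethoxy-8,10,14-trimethylpentadeca-2,8-dienoic acid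
Conditions: Zn dust, NH4Cl, THF/MeOH/H2O, rt
Reagents that add atoms: none
Why: Reduction of the nitro group with zinc and NH4Cl is chemoselective in the presence of the alkenes, the carbamate and the silyl ethers.

Step 24
Reactants: 36 (2Z,6S,7S,8Z,10S,11R,12S,14R)-15-[3-amino-5-(TIPSO)phenyl]-7-(carbamoyloxy)-11-(TBSO)-6,12-dimethoxy-8,10,14-trimethylpentadeca-2,8-dienoic acid
Product: 37 11-O-TBS phenol-O-TIPS derivative of the target macrolactam
Conditions: bis(2-oxo-3-oxazolidinyl)phosphinic chloride, i-Pr2NEt, toluene, high dilution (about 1 mmol/L), 60 °C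
Reagents that add atoms: none
Why: Macrolactamisation through the mixed phosphinic anhydride under high dilution lets the aniline close the 19-membered ring, the carbamate NH2 being too weak a nucleophile to compete.

Step 25
Reactants: 37 11-O-TBS phenol-O-TIPS derivative of the target macrolactam
Product: 38 CNP0263527.1 (target)
Conditions: HF·pyridine, pyridine, THF, 0 °C to rt
Reagents that add atoms: none
Why: Fluoride-mediated desilylation cleaves both the aryl TIPS ether and the hindered C11 TBS ether without affecting the carbamate or the alkenes.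

Compound list
1 | methyl (S)-3-hydroxy-2-methylpropanoate | OC[C@H](C)C(=O)OC | starting material
2 | methyl (S)-3-[(tert-butyldimethylsilyl)oxy]-2-methylpropanoate | CC(C)(C)[Si](C)(C)OC[C@H](C)C(=O)OC | intermediate
3 | (R)-3-[(tert-butyldimethylsilyl)oxy]-2-methylpropan-1-ol | CC(C)(C)[Si](C)(C)OC[C@H](C)CO | intermediate
4 | acrolein (prop-2-enal) | C=CC=O | starting material
5 | benzoic anhydride | O=C(OC(=O)c1ccccc1)c1ccccc1 | starting material
6 | prop-2-ene-1,1-diyl dibenzoate | C=CC(OC(=O)c1ccccc1)OC(=O)c1ccccc1 | intermediate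
7 | (3S,4R,5S)-6-(TBSO)-4-hydroxy-5-methylhex-1-en-3-yl benzoate | CC(C)(C)[Si](C)(C)OC[C@H](C)[C@@H](O)[C@@H](OC(=O)c1ccccc1)C=C | intermediate
8 | (3S,4R,5S)-4,6-bis(TBSO)-5-methylhex-1-en-3-yl benzoate | CC(C)(C)[Si](C)(C)OC[C@H](C)[C@@H](O[Si](C)(C)C(C)(C)C)[C@@H](OC(=O)c1ccccc1)C=C | intermediate
9 | (3S,4R,5S)-4,6-bis(TBSO)-5-methylhex-1-en-3-ol | CC(C)(C)[Si](C)(C)OC[C@H](C)[C@@H](O[Si](C)(C)C(C)(C)C)[C@@H](O)C=C | intermediate
10 | methacryloyl chloride (2-methylprop-2-enoyl chloride) | CC(=C)C(=O)Cl | starting material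
11 | (3S,4R,5S)-4,6-bis(TBSO)-5-methylhex-1-en-3-yl 2-methylprop-2-enoate | CC(C)(C)[Si](C)(C)OC[C@H](C)[C@@H](O[Si](C)(C)C(C)(C)C)[C@@H](OC(=O)C(C)=C)C=C | intermediate
12 | (5S)-5-[(1R,2S)-1,3-bis(TBSO)-2-methylpropyl]-3-methylfuran-2(5H)-one (butenolide) | CC(C)(C)[Si](C)(C)OC[C@H](C)[C@@H](O[Si](C)(C)C(C)(C)C)[C@H]1OC(=O)C(C)=C1 | intermediate (not isolated)
13 | (3S,5S)-5-[(1R,2S)-1,3-bis(TBSO)-2-methylpropyl]-3-methyloxolan-2-one (cis-lactone) | CC(C)(C)[Si](C)(C)OC[C@H](C)[C@@H](O[Si](C)(C)C(C)(C)C)[C@H]1OC(=O)[C@@H](C)C1 | intermediate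
14 | (2S,4S,5R,6S)-5,7-bis(TBSO)-2,6-dimethylheptane-1,4-diol | CC(C)(C)[Si](C)(C)OC[C@H](C)[C@@H](O[Si](C)(C)C(C)(C)C)[C@@H](O)C[C@H](C)CO | intermediate
15 | (2S,3R,4S,6S)-1,3-bis(TBSO)-7-iodo-2,6-dimethylheptan-4-ol | CC(C)(C)[Si](C)(C)OC[C@H](C)[C@@H](O[Si](C)(C)C(C)(C)C)[C@@H](O)C[C@H](C)CI | intermediate
16 | (2S,3R,4S,6S)-1,3-bis(TBSO)-7-iodo-4-methoxy-2,6-dimethylheptane | CC(C)(C)[Si](C)(C)OC[C@H](C)[C@@H](O[Si](C)(C)C(C)(C)C)[C@@H](OC)C[C@H](C)CI | intermediate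
17 | 3-bromo-5-nitrophenol | Oc1cc(Br)cc([N+](=O)[O-])c1 | starting material
18 | (3-bromo-5-nitrophenoxy)triisopropylsilane | CC(C)[Si](Oc1cc(Br)cc([N+](=O)[O-])c1)(C(C)C)C(C)C | intermediate
19 | [(2S,4S,5R,6S)-5,7-bis(TBSO)-4-methoxy-2,6-dimethylheptyl]zinc iodide | CC(C)(C)[Si](C)(C)OC[C@H](C)[C@@H](O[Si](C)(C)C(C)(C)C)[C@@H](OC)C[C@H](C)C[Zn]I | intermediate (not isolated)
20 | (2S,3R,4S,6R)-1,3-bis(TBSO)-4-methoxy-2,6-dimethyl-7-[3-nitro-5-(TIPSO)phenyl]heptane | CC(C)(C)[Si](C)(C)OC[C@H](C)[C@@H](O[Si](C)(C)C(C)(C)C)[C@@H](OC)C[C@H](C)Cc1cc(O[Si](C(C)C)(C(C)C)C(C)C)cc([N+](=O)[O-])c1 | intermediate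
21 | (2S,3R,4S,6R)-3-(TBSO)-4-methoxy-2,6-dimethyl-7-[3-nitro-5-(TIPSO)phenyl]heptan-1-ol | OC[C@H](C)[C@@H](O[Si](C)(C)C(C)(C)C)[C@@H](OC)C[C@H](C)Cc1cc(O[Si](C(C)C)(C(C)C)C(C)C)cc([N+](=O)[O-])c1 | intermediate
22 | (2R,3R,4S,6R)-3-(TBSO)-4-methoxy-2,6-dimethyl-7-[3-nitro-5-(TIPSO)phenyl]heptanal | O=C[C@H](C)[C@@H](O[Si](C)(C)C(C)(C)C)[C@@H](OC)C[C@H](C)Cc1cc(O[Si](C(C)C)(C(C)C)C(C)C)cc([N+](=O)[O-])c1 | intermediate
23 | ethyl 2-[bis(2,2,2-trifluoroethoxy)phosphoryl]propanoate | CCOC(=O)C(C)P(=O)(OCC(F)(F)F)OCC(F)(F)F | starting material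
24 | ethyl (2Z,4S,5R,6S,8R)-5-(TBSO)-6-methoxy-2,4,8-trimethyl-9-[3-nitro-5-(TIPSO)phenyl]non-2-enoate | CCOC(=O)/C(C)=C\[C@H](C)[C@@H](O[Si](C)(C)C(C)(C)C)[C@@H](OC)C[C@H](C)Cc1cc(O[Si](C(C)C)(C(C)C)C(C)C)cc([N+](=O)[O-])c1 | intermediate
25 | (2Z,4S,5R,6S,8R)-5-(TBSO)-6-methoxy-2,4,8-trimethyl-9-[3-nitro-5-(TIPSO)phenyl]non-2-en-1-ol | OC/C(C)=C\[C@H](C)[C@@H](O[Si](C)(C)C(C)(C)C)[C@@H](OC)C[C@H](C)Cc1cc(O[Si](C(C)C)(C(C)C)C(C)C)cc([N+](=O)[O-])c1 | intermediate
26 | (2Z,4S,5R,6S,8R)-5-(TBSO)-6-methoxy-2,4,8-trimethyl-9-[3-nitro-5-(TIPSO)phenyl]non-2-enal | O=C/C(C)=C\[C@H](C)[C@@H](O[Si](C)(C)C(C)(C)C)[C@@H](OC)C[C@H](C)Cc1cc(O[Si](C(C)C)(C(C)C)C(C)C)cc([N+](=O)[O-])c1 | intermediate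
27 | allyl methyl ether (3-methoxyprop-1-ene) | COCC=C | starting material
28 | [(2Z)-3-methoxyprop-2-en-1-yl]bis(isopinocampheyl)borane, Ipc groups as in (+)-Ipc2BOMe | CO/C=C\CB([C@H]1C[C@H]2C[C@@H]([C@@H]1C)C2(C)C)[C@H]1C[C@H]2C[C@@H]([C@@H]1C)C2(C)C | intermediate (not isolated)
29 | (3S,4S,5Z,7S,8R,9S,11R)-8-(TBSO)-3,9-dimethoxy-5,7,11-trimethyl-12-[3-nitro-5-(TIPSO)phenyl]dodeca-1,5-dien-4-ol | C=C[C@H](OC)[C@@H](O)/C(C)=C\[C@H](C)[C@@H](O[Si](C)(C)C(C)(C)C)[C@@H](OC)C[C@H](C)Cc1cc(O[Si](C(C)C)(C(C)C)C(C)C)cc([N+](=O)[O-])c1 | intermediate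
30 | N-(trichloroacetyl)carbamate of 29 at O7 | C=C[C@H](OC)[C@@H](OC(=O)NC(=O)C(Cl)(Cl)Cl)/C(C)=C\[C@H](C)[C@@H](O[Si](C)(C)C(C)(C)C)[C@@H](OC)C[C@H](C)Cc1cc(O[Si](C(C)C)(C(C)C)C(C)C)cc([N+](=O)[O-])c1 | intermediate (not isolated)
31 | (3S,4S,5Z,7S,8R,9S,11R)-8-(TBSO)-3,9-dimethoxy-5,7,11-trimethyl-12-[3-nitro-5-(TIPSO)phenyl]dodeca-1,5-dien-4-yl carbamate | C=C[C@H](OC)[C@@H](OC(N)=O)/C(C)=C\[C@H](C)[C@@H](O[Si](C)(C)C(C)(C)C)[C@@H](OC)C[C@H](C)Cc1cc(O[Si](C(C)C)(C(C)C)C(C)C)cc([N+](=O)[O-])c1 | intermediate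
32 | methyl (Z)-3-iodoprop-2-enoate | COC(=O)/C=C\I | starting material
33 | 9-[(3S,4S,5Z,7S,8R,9S,11R)-4-(carbamoyloxy)-8-(TBSO)-3,9-dimethoxy-5,7,11-trimethyl-12-[3-nitro-5-(TIPSO)phenyl]dodec-5-en-1-yl]-9-borabicyclo[3.3.1]nonane | C1CCC2CCCC1B2CC[C@H](OC)[C@@H](OC(N)=O)/C(C)=C\[C@H](C)[C@@H](O[Si](C)(C)C(C)(C)C)[C@@H](OC)C[C@H](C)Cc1cc(O[Si](C(C)C)(C(C)C)C(C)C)cc([N+](=O)[O-])c1 | intermediate (not isolated)
34 | methyl (2Z,6S,7S,8Z,10S,11R,12S,14R)-7-(carbamoyloxy)-11-(TBSO)-6,12-dimethoxy-8,10,14-trimethyl-15-[3-nitro-5-(TIPSO)phenyl]pentadeca-2,8-dienoate | COC(=O)/C=C\CC[C@H](OC)[C@@H](OC(N)=O)/C(C)=C\[C@H](C)[C@@H](O[Si](C)(C)C(C)(C)C)[C@@H](OC)C[C@H](C)Cc1cc(O[Si](C(C)C)(C(C)C)C(C)C)cc([N+](=O)[O-])c1 | intermediate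
35 | (2Z,6S,7S,8Z,10S,11R,12S,14R)-7-(carbamoyloxy)-11-(TBSO)-6,12-dimethoxy-8,10,14-trimethyl-15-[3-nitro-5-(TIPSO)phenyl]pentadeca-2,8-dienoic acid | OC(=O)/C=C\CC[C@H](OC)[C@@H](OC(N)=O)/C(C)=C\[C@H](C)[C@@H](O[Si](C)(C)C(C)(C)C)[C@@H](OC)C[C@H](C)Cc1cc(O[Si](C(C)C)(C(C)C)C(C)C)cc([N+](=O)[O-])c1 | intermediate
36 | (2Z,6S,7S,8Z,10S,11R,12S,14R)-15-[3-amino-5-(TIPSO)phenyl]-7-(carbamoyloxy)-11-(TBSO)-6,12-dimethoxy-8,10,14-trimethylpentadeca-2,8-dienoic acid | OC(=O)/C=C\CC[C@H](OC)[C@@H](OC(N)=O)/C(C)=C\[C@H](C)[C@@H](O[Si](C)(C)C(C)(C)C)[C@@H](OC)C[C@H](C)Cc1cc(O[Si](C(C)C)(C(C)C)C(C)C)cc(N)c1 | intermediate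
37 | target macrolactam bearing TBS on O11 and TIPS on the phenol oxygen (2Z,8Z; 6S,7S,10S,11R,12S,14R) | CO[C@H]1C[C@H](C)Cc2cc(O[Si](C(C)C)(C(C)C)C(C)C)cc(c2)NC(=O)/C=C\CC[C@H](OC)[C@@H](OC(N)=O)/C(C)=C\[C@H](C)[C@H]1O[Si](C)(C)C(C)(C)C | intermediate
38 | CNP0263527.1, 19-membered ansa macrolactam (2Z,8Z; 6S,7S,10S,11R,12S,14R) | CO[C@H]1C[C@H](C)Cc2cc(O)cc(c2)NC(=O)/C=C\CC[C@H](OC)[C@@H](OC(N)=O)/C(C)=C\[C@H](C)[C@H]1O | target

Total step count: 25. Longest linear sequence: 23 steps (steps 1, 2, 4–11 and 13–25); steps 3 and 12 prepare side components.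

Steps most likely to fail

Step 4. The benzoyl group may migrate between O12 and O11 under the basic conditions, and catalyst control may be incomplete against the bias of the C10 stereocentre. The fallback sets out from 3 and comes back at 9. Alcohol 3 is oxidised (TEMPO, PhI(OAc)2) to (S)-3-(TBSO)-2-methylpropanal F1. Addition of vinylmagnesium bromide (Felkin-type, expected to favour the needed epimer) gives (3S,4S)-5-(TBSO)-4-methylpent-1-en-3-ol F2. Sharpless epoxidation under kinetic-resolution conditions (Ti(O-i-Pr)4, D-(−)-diisopropyl tartrate, t-BuOOH) should epoxidise only this carbinol epimer quickly and give the anti epoxy alcohol (1R,2S)-3-(TBSO)-2-methyl-1-[(2S)-oxiran-2-yl]propan-1-ol F3. Silylation (TBSOTf, 2,6-lutidine) gives (2S)-2-[(1R,2S)-1,3-bis(TBSO)-2-methylpropyl]oxirane F4. One-carbon homologation of the terminal epoxide with dimethylsulfonium methylide (Me3SI, n-BuLi, THF) gives the allylic alcohol 9.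

Step 10. Ring closure of the activated 1,4-diol by O12 to a tetrahydrofuran may compete with iodide displacement, and the iodo alcohol may cyclise on standing. The fallback sets out from 13 and comes back at 16. Aminolysis of the lactone (MeNHOMe·HCl, Me3Al, CH2Cl2) gives (2S,4S,5R,6S)-5,7-bis(TBSO)-4-hydroxy-N-methoxy-N,2,6-trimethylheptanamide F5, which is methylated at once (Me3OBF4, 1,8-bis(dimethylamino)naphthalene) to (2S,4S,5R,6S)-5,7-bis(TBSO)-N,4-dimethoxy-N,2,6-trimethylheptanamide F6. Reduction of the amide with LiH2NBH3 gives (2S,4S,5R,6S)-5,7-bis(TBSO)-4-methoxy-2,6-dimethylheptan-1-ol F7, in which O12 is already capped. Appel-type iodination (I2, PPh3, imidazole) then gives 16.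

Step 24. The aniline is a weak nucleophile, so oligomerisation and Z-to-E isomerisation of the activated cis-enoic acid may compete with ring closure. The fallback closes the ring at C3–C4 instead; it sets out from 31 and comes back at 37. Reduction of the nitro group (Zn, NH4Cl) gives the aniline (3S,4S,5Z,7S,8R,9S,11R)-12-[3-amino-5-(TIPSO)phenyl]-8-(TBSO)-3,9-dimethoxy-5,7,11-trimethyldodeca-1,5-dien-4-yl carbamate F8. Amide formation with (Z)-3-iodoacrylic acid and a carbodiimide at 0 °C gives the (Z)-3-iodoprop-2-enamide F9. Hydroboration with 9-BBN gives the alkylborane F10 (not isolated), and intramolecular B-alkyl Suzuki–Miyaura macrocyclisation (Pd(dppf)Cl2, AsPh3, aq. K3PO4, DMF/THF, high dilution) gives 37.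

Further compounds
F1 | step 4 | (S)-3-(TBSO)-2-methylpropanal | CC(C)(C)[Si](C)(C)OC[C@H](C)C=O
F2 | step 4 | (3S,4S)-5-(TBSO)-4-methylpent-1-en-3-ol | CC(C)(C)[Si](C)(C)OC[C@H](C)[C@@H](O)C=C
F3 | step 4 | (1R,2S)-3-(TBSO)-2-methyl-1-[(2S)-oxiran-2-yl]propan-1-ol | CC(C)(C)[Si](C)(C)OC[C@H](C)[C@@H](O)[C@@H]1CO1
F4 | step 4 | (2S)-2-[(1R,2S)-1,3-bis(TBSO)-2-methylpropyl]oxirane | CC(C)(C)[Si](C)(C)OC[C@H](C)[C@@H](O[Si](C)(C)C(C)(C)C)[C@@H]1CO1
F5 | step 10 | (2S,4S,5R,6S)-5,7-bis(TBSO)-4-hydroxy-N-methoxy-N,2,6-trimethylheptanamide | CC(C)(C)[Si](C)(C)OC[C@H](C)[C@@H](O[Si](C)(C)C(C)(C)C)[C@@H](O)C[C@H](C)C(=O)N(C)OC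
F6 | step 10 | (2S,4S,5R,6S)-5,7-bis(TBSO)-N,4-dimethoxy-N,2,6-trimethylheptanamide | CC(C)(C)[Si](C)(C)OC[C@H](C)[C@@H](O[Si](C)(C)C(C)(C)C)[C@@H](OC)C[C@H](C)C(=O)N(C)OC
F7 | step 10 | (2S,4S,5R,6S)-5,7-bis(TBSO)-4-methoxy-2,6-dimethylheptan-1-ol | CC(C)(C)[Si](C)(C)OC[C@H](C)[C@@H](O[Si](C)(C)C(C)(C)C)[C@@H](OC)C[C@H](C)CO
F8 | step 24 | (3S,4S,5Z,7S,8R,9S,11R)-12-[3-amino-5-(TIPSO)phenyl]-8-(TBSO)-3,9-dimethoxy-5,7,11-trimethyldodeca-1,5-dien-4-yl carbamate | C=C[C@H](OC)[C@@H](OC(N)=O)/C(C)=C\[C@H](C)[C@@H](O[Si](C)(C)C(C)(C)C)[C@@H](OC)C[C@H](C)Cc1cc(O[Si](C(C)C)(C(C)C)C(C)C)cc(N)c1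
F9 | step 24 | N-aryl (Z)-3-iodoprop-2-enamide of F8 | C=C[C@H](OC)[C@@H](OC(N)=O)/C(C)=C\[C@H](C)[C@@H](O[Si](C)(C)C(C)(C)C)[C@@H](OC)C[C@H](C)Cc1cc(O[Si](C(C)C)(C(C)C)C(C)C)cc(NC(=O)/C=C\I)c1
F10 | step 24 | B-alkyl-9-borabicyclo[3.3.1]nonane from F9, boron on C4 | C1CCC2CCCC1B2CC[C@H](OC)[C@@H](OC(N)=O)/C(C)=C\[C@H](C)[C@@H](O[Si](C)(C)C(C)(C)C)[C@@H](OC)C[C@H](C)Cc1cc(O[Si](C(C)C)(C(C)C)C(C)C)cc(NC(=O)/C=C\I)c1
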